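**Strategy**

Everything rests on disconnecting the O1–C8a aryl ether bond of flavanone ring C, the one ring C bond that lies away from both the C2 stereocentre and the enolisable C3–C4 ketone unit. A palladium-catalysed intramolecular etherification joins the C2 hydroxyl to the ring A aryl bromide and closes ring C in one operation at the flavan-4-ol oxidation level, where no retro-oxa-Michael racemisation can occur. Its precursor is an open-chain syn-1,3-diol: an (S)-configured carbinol on ring B, which already carries the tribenzylated apigenin unit at C3', linked through CH2 to a carbinol on a 2-bromo-4,6-bis(benzyloxy)phenyl ring A. Oxidation at C4 and hydrogenolysis then give the target.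

Key step: step 13

Remark on the chemistry (flavanone numbering is used for the open chain too): the C4 hydroxyl of the cyclisation precursor is left unprotected, because beside the arylpalladium centre its alkoxide can form only a five-membered C,O-chelate that can neither reductively eliminate nor bring its carbinol hydrogen to the metal.

**Route**

Step 1
Reactants: 1 5-bromoresorcinol
Product: 2 1,3-bis(benzyloxy)-5-bromobenzene
Conditions: BnBr, K2CO3, DMF, rt
Reagents that add atoms: benzyl bromide, BrCc1ccccc1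
Why: Williamson etherification of both phenoxides with a reactive benzylic halide, with no competing nucleophilic site in the molecule.

Step 2
Reactants: 2 1,3-bis(benzyloxy)-5-bromobenzene
Product: 4 2,4-bis(benzyloxy)-6-bromobenzaldehyde, via aryl iminium dichlorophosphate 3 (not isolated)
Conditions: POCl3, DMF, 0 to 70 °C; then aq NaOAc
Reagents that add atoms: N,N-dimethylformamide, CN(C)C=O; water, O
Why: Vilsmeier–Haack formylation, in which the chloroiminium ion should attack the carbon next to bromine that is activated by one para and one ortho ether (the usual site in 1-bromo-3,5-dialkoxybenzenes) and not the carbon flanked by both ethers, under conditions that benzyl ethers tolerate better than a Lewis-acid Friedel–Crafts acetylation.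

Step 3
Reactants: 4 2,4-bis(benzyloxy)-6-bromobenzaldehyde
Product: 5 1-[2,4-bis(benzyloxy)-6-bromophenyl]ethan-1-ol (racemic)
Conditions: MeMgBr, THF, 0 °C; aq NH4Cl
Reagents that add atoms: methylmagnesium bromide, C[Mg]Br
Why: Grignard addition to the aldehyde, much faster at 0 °C than bromine–magnesium exchange, gives a racemic carbinol whose stereocentre is erased in step 4.

Step 4
Reactants: 5 1-[2,4-bis(benzyloxy)-6-bromophenyl]ethan-1-ol
Product: 6 1-[2,4-bis(benzyloxy)-6-bromophenyl]ethan-1-one
Conditions: Dess–Martin periodinane, NaHCO3, CH2Cl2, 0 °C to rt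
Reagents that add atoms: none
Why: Dess–Martin oxidation of a secondary benzylic alcohol, buffered with bicarbonate because the electron-rich benzylic carbinol is acid-labile.

Step 5
Reactants: 7 apigenin
Product: 8 7-(benzyloxy)-2-[4-(benzyloxy)phenyl]-5-hydroxy-4H-chromen-4-one (7,4'-di-O-benzylapigenin)
Conditions: BnBr (2.1 equiv), K2CO3, DMF, rt
Reagents that add atoms: benzyl bromide, BrCc1ccccc1
Why: Williamson etherification that should stop at the acidic 7- and 4'-phenols, since the 5-hydroxyl is held in a hydrogen bond to the C4 carbonyl and does not react with a limited amount of halide and a weak base at room temperature.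

Step 6
Reactants: 8 7,4'-di-O-benzylapigenin
Product: 9 7-(benzyloxy)-2-[4-(benzyloxy)phenyl]-5-hydroxy-6-iodo-4H-chromen-4-one
Conditions: BnMe3N+ ICl2−, CaCO3, CH2Cl2/MeOH, rt
Reagents that add atoms: benzyltrimethylammonium dichloroiodate, C[N+](C)(C)Cc1ccccc1.Cl[I-]Cl
Why: electrophilic aromatic iodination of the only phenolic ring, in which the free chelated 5-hydroxyl under carbonate buffering should direct iodine to its ortho position C6 (the known preference of 5-hydroxy-7-alkoxyflavones, whereas 5,7-dialkoxyflavones react at C8), so iodination before the last benzylation fixes the 6-linkage.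

Step 7
Reactants: 9 6-iodo-7,4'-di-O-benzylapigenin
Product: 10 5,7-bis(benzyloxy)-2-[4-(benzyloxy)phenyl]-6-iodo-4H-chromen-4-one
Conditions: BnBr, K2CO3, DMF, 70 °C
Reagents that add atoms: benzyl bromide, BrCc1ccccc1
Why: Williamson etherification of the hydrogen-bonded, hindered 5-phenol, which needs the polar solvent and heat but has no competing site left.

Step 8
Reactants: 11 3-bromo-4-hydroxybenzaldehyde
Product: 12 4-(benzyloxy)-3-bromobenzaldehyde
Conditions: BnBr, K2CO3, DMF, rt
Reagents that add atoms: benzyl bromide, BrCc1ccccc1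
Why: Williamson etherification of an acidic para-formyl phenol, with the aldehyde inert to carbonate.

Step 9
Reactants: 12 4-(benzyloxy)-3-bromobenzaldehyde
Product: 13 4-(benzyloxy)-3-(4,4,5,5-tetramethyl-1,3,2-dioxaborolan-2-yl)benzaldehyde
Conditions: B2pin2, Pd(dppf)Cl2 (3 mol %), KOAc, 1,4-dioxane, 85 °C
Reagents that add atoms: bis(pinacolato)diboron, CC1(C)OB(OC1(C)C)B1OC(C)(C)C(C)(C)O1
Why: Miyaura borylation of an aryl bromide, which tolerates the aldehyde and, with acetate as the base, does not go on to biaryl homocoupling.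

Step 10
Reactants: 10 6-iodo-tri-O-benzylapigenin; 13 ring B pinacol boronate
Product: 14 4-(benzyloxy)-3-{5,7-bis(benzyloxy)-2-[4-(benzyloxy)phenyl]-4-oxo-4H-chromen-6-yl}benzaldehyde
Conditions: Pd(OAc)2 (5 mol %), SPhos (10 mol %), K3PO4, PhMe/H2O, 90 °C
Reagents that add atoms: none
Why: Suzuki–Miyaura coupling to a tri-ortho-substituted biaryl, for which the bulky dialkylbiarylphosphine is suited, with the halide on the doubly flanked flavone carbon and boron on the partner less prone to protodeboronation, and with no other carbon–halogen bond present at this stage.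

Step 11
Reactants: 6 ring A methyl ketone; 14 biaryl aldehyde
Product: 16 (3S)-1-[2,4-bis(benzyloxy)-6-bromophenyl]-3-[4-(benzyloxy)-3-(tri-O-benzylapigenin-6-yl)phenyl]-3-hydroxypropan-1-one, via diisopinocampheylboron enolate 15 (not isolated)
Conditions: 6, (+)-Ipc2BCl, Et3N, CH2Cl2/Et2O, 0 °C; then 14, −78 to −20 °C; then MeOH, pH 7 buffer, H2O2, 0 °C
Reagents that add atoms: none
Why: Paterson-type boron aldol, in which the chloroborane and amine enolise the methyl ketone on its only enolisable side and the enolate adds through a cyclic six-membered boron-bound transition state, where the isopinocampheyl ligands of the (+)-reagent should steer attack to the Si face of the aldehyde and so set the (S)-carbinol that becomes C2, the flavone carbonyl being a vinylogous ester and no electrophile here.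

Step 12
Reactants: 16 (S)-aldol adduct
Product: 18 (1S,3R)-3-[2,4-bis(benzyloxy)-6-bromophenyl]-1-[4-(benzyloxy)-3-(tri-O-benzylapigenin-6-yl)phenyl]propane-1,3-diol (syn), via diethylboron chelate 17 (not isolated)
Conditions: Et2BOMe, THF/MeOH (4:1), −78 °C; NaBH4, −78 to −40 °C; then MeOH co-evaporation
Reagents that add atoms: none
Why: Narasaka–Prasad reduction, in which the diethylboron chelate locks the β-hydroxy ketone in a half-chair and borohydride adds axially, which should give the 1,3-syn diol with the (R)-carbinol at C4, while the less electrophilic flavone carbonyl is left alone at low temperature.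

Step 13
Reactants: 18 syn diol
Product: 19 (2S,4R)-5,7-bis(benzyloxy)-2-[4-(benzyloxy)-3-(tri-O-benzylapigenin-6-yl)phenyl]chroman-4-ol
Conditions: Pd(OAc)2 (5 mol %), RockPhos (7.5 mol %), Cs2CO3, PhMe, 80 °C
Reagents that add atoms: none
Why: Zerovalent palladium, formed in the flask from Pd(OAc)2 and the bulky di-tert-butylbiarylphosphine, inserts into the C8a–Br bond, carbonate-assisted deprotonation of the C2 hydroxyl gives a seven-membered aryl(alkoxo)palladium chelate, and C–O reductive elimination forms O1–C8a. The closest known reaction type is the Buchwald–Hartwig-type intramolecular etherification of secondary alcohols with aryl bromides to chromans, which runs without loss of carbinol configuration. Ring C, six-membered, is closed by delivery of the tethered oxygen to the aryl carbon from that palladacycle, a 6-exo-type closure at an sp2 carbon. No stereocentre is made: the C2–O bond is never broken, so the (S) configuration from step 11 is carried over, and C4 is a spectator that step 14 oxidises away. The step needs chemoselectivity between the two hydroxyls and against β-hydride elimination: the C4 alkoxide can reach palladium only in a five-membered C,O-chelate that cannot reductively eliminate (a four-membered ether) and holds its carbinol hydrogen away from the metal, and the bulky ligand should make reductive elimination from the C2 alkoxide faster than β-hydride loss. Because the base meets a diol and not a β-hydroxy ketone, retro-aldol cleavage and elimination to a chalcone are excluded.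

Step 14
Reactants: 19 (2S,4R)-flavan-4-ol
Product: 20 (2S)-5,7-bis(benzyloxy)-2-[4-(benzyloxy)-3-(tri-O-benzylapigenin-6-yl)phenyl]chroman-4-one
Conditions: Dess–Martin periodinane, NaHCO3, CH2Cl2, 0 °C to rt
Reagents that add atoms: none
Why: Dess–Martin oxidation of the benzylic C4 carbinol under buffered, non-basic conditions, so that the acid-labile flavan-4-ol is not ionised and the new flavanone, which has no free 5-hydroxyl, is not opened to the chalcone and keeps C2 intact.

Step 15
Reactants: 20 hexa-O-benzyl flavanone–flavone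
Product: 21 (2S)-5,7-dihydroxy-2-{4-hydroxy-3-[5,7-dihydroxy-2-(4-hydroxyphenyl)-4-oxo-4H-chromen-6-yl]phenyl}chroman-4-one (CNP0277421.1)
Conditions: H2 (1 atm), 10% Pd/C, THF/MeOH, rt
Reagents that add atoms: none
Why: catalytic hydrogenolysis of the six aryl benzyl ethers under neutral conditions, which should leave the vinylogous-ester carbonyls, the flavone double bond and the C2 stereocentre untouched if the reaction is stopped when hydrogen uptake ends.

**Compound list**

1 | 5-bromoresorcinol | Oc1cc(O)cc(Br)c1 | starting material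
2 | 1,3-bis(benzyloxy)-5-bromobenzene | Brc1cc(OCc2ccccc2)cc(OCc2ccccc2)c1 | intermediate
3 | N-{[2,4-bis(benzyloxy)-6-bromophenyl]methylidene}-N-methylmethanaminium dichlorophosphate | C[N+](C)=Cc1c(Br)cc(OCc2ccccc2)cc1OCc1ccccc1.[O-]P(=O)(Cl)Cl | intermediate
4 | 2,4-bis(benzyloxy)-6-bromobenzaldehyde | O=Cc1c(Br)cc(OCc2ccccc2)cc1OCc1ccccc1 | intermediate
5 | 1-[2,4-bis(benzyloxy)-6-bromophenyl]ethan-1-ol (racemic) | CC(O)c1c(Br)cc(OCc2ccccc2)cc1OCc1ccccc1 | intermediate
6 | 1-[2,4-bis(benzyloxy)-6-bromophenyl]ethan-1-one | CC(=O)c1c(Br)cc(OCc2ccccc2)cc1OCc1ccccc1 | intermediate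
7 | apigenin | O=c1cc(-c2ccc(O)cc2)oc2cc(O)cc(O)c12 | starting material
8 | 7-(benzyloxy)-2-[4-(benzyloxy)phenyl]-5-hydroxy-4H-chromen-4-one | O=c1cc(-c2ccc(OCc3ccccc3)cc2)oc2cc(OCc3ccccc3)cc(O)c12 | intermediate
9 | 7-(benzyloxy)-2-[4-(benzyloxy)phenyl]-5-hydroxy-6-iodo-4H-chromen-4-one | O=c1cc(-c2ccc(OCc3ccccc3)cc2)oc2cc(OCc3ccccc3)c(I)c(O)c12 | intermediate
10 | 5,7-bis(benzyloxy)-2-[4-(benzyloxy)phenyl]-6-iodo-4H-chromen-4-one | O=c1cc(-c2ccc(OCc3ccccc3)cc2)oc2cc(OCc3ccccc3)c(I)c(OCc3ccccc3)c12 | intermediate
11 | 3-bromo-4-hydroxybenzaldehyde | O=Cc1ccc(O)c(Br)c1 | starting material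
12 | 4-(benzyloxy)-3-bromobenzaldehyde | O=Cc1ccc(OCc2ccccc2)c(Br)c1 | intermediate
13 | 4-(benzyloxy)-3-(4,4,5,5-tetramethyl-1,3,2-dioxaborolan-2-yl)benzaldehyde | O=Cc1ccc(OCc2ccccc2)c(B2OC(C)(C)C(C)(C)O2)c1 | intermediate
14 | 4-(benzyloxy)-3-{5,7-bis(benzyloxy)-2-[4-(benzyloxy)phenyl]-4-oxo-4H-chromen-6-yl}benzaldehyde | O=Cc1ccc(OCc2ccccc2)c(-c2c(OCc3ccccc3)cc3oc(-c4ccc(OCc5ccccc5)cc4)cc(=O)c3c2OCc2ccccc2)c1 | intermediate
15 | {1-[2,4-bis(benzyloxy)-6-bromophenyl]ethenyloxy}bis(isopinocampheyl)borane, Ipc groups as in (+)-Ipc2BCl | C=C(OB([C@H]1C[C@H]2C[C@@H]([C@@H]1C)C2(C)C)[C@H]1C[C@H]2C[C@@H]([C@@H]1C)C2(C)C)c1c(Br)cc(OCc2ccccc2)cc1OCc1ccccc1 | intermediate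
16 | (3S)-1-[2,4-bis(benzyloxy)-6-bromophenyl]-3-(4-(benzyloxy)-3-{5,7-bis(benzyloxy)-2-[4-(benzyloxy)phenyl]-4-oxo-4H-chromen-6-yl}phenyl)-3-hydroxypropan-1-one | O=C(C[C@@H](c1ccc(OCc2ccccc2)c(-c2c(OCc3ccccc3)cc3oc(-c4ccc(OCc5ccccc5)cc4)cc(=O)c3c2OCc2ccccc2)c1)O)c1c(Br)cc(OCc2ccccc2)cc1OCc1ccccc1 | intermediate
17 | O-diethylboryl derivative (boron chelate) of 16, (3S) | O=C(C[C@@H](c1ccc(OCc2ccccc2)c(-c2c(OCc3ccccc3)cc3oc(-c4ccc(OCc5ccccc5)cc4)cc(=O)c3c2OCc2ccccc2)c1)OB(CC)CC)c1c(Br)cc(OCc2ccccc2)cc1OCc1ccccc1 | intermediate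
18 | (1S,3R)-3-[2,4-bis(benzyloxy)-6-bromophenyl]-1-(4-(benzyloxy)-3-{5,7-bis(benzyloxy)-2-[4-(benzyloxy)phenyl]-4-oxo-4H-chromen-6-yl}phenyl)propane-1,3-diol | O[C@@H](c1c(Br)cc(OCc2ccccc2)cc1OCc1ccccc1)C[C@@H](c1ccc(OCc2ccccc2)c(-c2c(OCc3ccccc3)cc3oc(-c4ccc(OCc5ccccc5)cc4)cc(=O)c3c2OCc2ccccc2)c1)O | intermediate
19 | (2S,4R)-5,7-bis(benzyloxy)-2-(4-(benzyloxy)-3-{5,7-bis(benzyloxy)-2-[4-(benzyloxy)phenyl]-4-oxo-4H-chromen-6-yl}phenyl)chroman-4-ol | O[C@@H]1C[C@@H](c2ccc(OCc3ccccc3)c(-c3c(OCc4ccccc4)cc4oc(-c5ccc(OCc6ccccc6)cc5)cc(=O)c4c3OCc3ccccc3)c2)Oc2cc(OCc3ccccc3)cc(OCc3ccccc3)c21 | intermediate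
20 | (2S)-5,7-bis(benzyloxy)-2-(4-(benzyloxy)-3-{5,7-bis(benzyloxy)-2-[4-(benzyloxy)phenyl]-4-oxo-4H-chromen-6-yl}phenyl)chroman-4-one | O=C1C[C@@H](c2ccc(OCc3ccccc3)c(-c3c(OCc4ccccc4)cc4oc(-c5ccc(OCc6ccccc6)cc5)cc(=O)c4c3OCc3ccccc3)c2)Oc2cc(OCc3ccccc3)cc(OCc3ccccc3)c21 | intermediate
21 | (2S)-5,7-dihydroxy-2-{4-hydroxy-3-[5,7-dihydroxy-2-(4-hydroxyphenyl)-4-oxo-4H-chromen-6-yl]phenyl}chroman-4-one | O=C1C[C@@H](c2ccc(O)c(-c3c(O)cc4oc(-c5ccc(O)cc5)cc(=O)c4c3O)c2)Oc2cc(O)cc(O)c21 | target

**Step count**

Total: 15 steps. Longest linear sequence: 9 steps (steps 5, 6, 7, 10, 11, 12, 13, 14, 15 from apigenin; the branch from 5-bromoresorcinol through steps 1–4 is equally long).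

**Steps most likely to fail**

Step 13 (key step). The arylpalladium intermediate may rest as the five-membered C4-alkoxide chelate, or the C2 alkoxide may lose a β-hydride, so that hydrodebromination and alcohol oxidation outrun C–O reductive elimination. The fallback masks the C4 oxygen and closes the ring with copper. It sets out from 18. TESCl and imidazole in CH2Cl2 at −20 °C should silylate the less hindered ring B carbinol to give the mono-triethylsilyl ether F1. TBSOTf and 2,6-lutidine then cap the hindered ring A carbinol to give the mixed bis-silyl ether F2. HF·pyridine buffered with pyridine in THF at 0 °C removes the more labile, less hindered triethylsilyl group to give the C4-O-silylated carbinol F3. An Ullmann-type intramolecular etherification (CuI, 3,4,7,8-tetramethyl-1,10-phenanthroline, Cs2CO3, toluene, 110 °C), in which copper alkoxides do not readily lose a β-hydride, closes ring C to the 4-O-silyl flavan F4. TBAF buffered with AcOH in THF removes the silyl group and the route is rejoined at 19.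

Step 11. Facial discrimination by the isopinocampheyl ligands may be incomplete, since boron aldols of methyl ketones are often only moderately selective; enolisation of the hindered ketone may be slow, or the chloroborane may reduce it. Partial selectivity would first be met by recrystallising 16 or 18. The fallback replaces the aldol by conjugate borylation and sets out from 6 and 14. Claisen–Schmidt condensation (KOH, EtOH/THF, rt) gives the (E)-chalcone F5. Copper-catalysed enantioselective β-borylation gives the (S)-β-boryl ketone F6; the conditions are CuCl, NaOtBu, the ferrocenyl diphosphine (R)-1-[(S)-2-(diphenylphosphino)ferrocenyl]ethyldicyclohexylphosphine or its antipode, B2pin2 and MeOH in THF at rt, with the antipode that delivers the (S)-boronate to be fixed on a model chalcone. Oxidation with NaBO3·4H2O in THF/H2O replaces boron by hydroxyl with retention and the route is rejoined at 16.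

Step 15. Over-reduction may occur (hydrogenolysis of the benzylic C2–O1 bond, reduction of the flavanone carbonyl or of the flavone C2=C3 bond), or the reaction may stall at partly benzylated stages as the polyphenol precipitates on the catalyst. The fallback is a non-reductive Lewis-acid debenzylation with BCl3 and pentamethylbenzene as cation scavenger in CH2Cl2 at −78 °C. It sets out from 20, comes back at 21, and makes no new compound (F0).

**Further compounds**

F1 | step 13 | 18 with the ring B carbinol oxygen (O1 of the later ring C) as triethylsilyl ether, configuration as in 18 | O[C@@H](c1c(Br)cc(OCc2ccccc2)cc1OCc1ccccc1)C[C@@H](c1ccc(OCc2ccccc2)c(-c2c(OCc3ccccc3)cc3oc(-c4ccc(OCc5ccccc5)cc4)cc(=O)c3c2OCc2ccccc2)c1)O[Si](CC)(CC)CC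
F2 | step 13 | 18 with the ring A carbinol oxygen as tert-butyldimethylsilyl ether and the ring B carbinol oxygen as triethylsilyl ether | CC(C)(C)[Si](C)(C)O[C@@H](c1c(Br)cc(OCc2ccccc2)cc1OCc1ccccc1)C[C@@H](c1ccc(OCc2ccccc2)c(-c2c(OCc3ccccc3)cc3oc(-c4ccc(OCc5ccccc5)cc4)cc(=O)c3c2OCc2ccccc2)c1)O[Si](CC)(CC)CC
F3 | step 13 | 18 with the ring A carbinol oxygen (C4 oxygen) as tert-butyldimethylsilyl ether and the ring B carbinol free | CC(C)(C)[Si](C)(C)O[C@@H](c1c(Br)cc(OCc2ccccc2)cc1OCc1ccccc1)C[C@@H](c1ccc(OCc2ccccc2)c(-c2c(OCc3ccccc3)cc3oc(-c4ccc(OCc5ccccc5)cc4)cc(=O)c3c2OCc2ccccc2)c1)O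
F4 | step 13 | 4-O-tert-butyldimethylsilyl ether of 19, (2S,4R) | CC(C)(C)[Si](C)(C)O[C@@H]1C[C@@H](c2ccc(OCc3ccccc3)c(-c3c(OCc4ccccc4)cc4oc(-c5ccc(OCc6ccccc6)cc5)cc(=O)c4c3OCc3ccccc3)c2)Oc2cc(OCc3ccccc3)cc(OCc3ccccc3)c21
F5 | step 11 | (E)-1-[2,4-bis(benzyloxy)-6-bromophenyl]-3-[4-(benzyloxy)-3-(tri-O-benzylapigenin-6-yl)phenyl]prop-2-en-1-one | O=C(/C=C/c1ccc(OCc2ccccc2)c(-c2c(OCc3ccccc3)cc3oc(-c4ccc(OCc5ccccc5)cc4)cc(=O)c3c2OCc2ccccc2)c1)c1c(Br)cc(OCc2ccccc2)cc1OCc1ccccc1
F6 | step 11 | (3S)-1-[2,4-bis(benzyloxy)-6-bromophenyl]-3-[4-(benzyloxy)-3-(tri-O-benzylapigenin-6-yl)phenyl]-3-(4,4,5,5-tetramethyl-1,3,2-dioxaborolan-2-yl)propan-1-one | O=C(C[C@@H](c1ccc(OCc2ccccc2)c(-c2c(OCc3ccccc3)cc3oc(-c4ccc(OCc5ccccc5)cc4)cc(=O)c3c2OCc2ccccc2)c1)B1OC(C)(C)C(C)(C)O1)c1c(Br)cc(OCc2ccccc2)cc1OCc1ccccc1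
F0 | step 15 | none | none
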